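**Retrosynthetic overview**
- The target comes from global O-debenzylation of a bis-benzyl lactone; the only ring (the γ-lactone) closes in the penultimate step, when a γ-hydroxy acid lactonises.
- The quaternary C5 carbinol is set by chelation-controlled MeMgBr addition to a C5 ketone, itself made from a Weinreb amide acid and an (E)-heptadec-13-enyl Grignard reagent (bromide from an alkyl–alkenyl Suzuki coupling).
- The Weinreb amide acid (C2–C5, with C3 and C4 already set) comes from ozonolysis/Pinnick cleavage of the E-alkene left by the key step.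
- Key step: a glycolate Ireland–Claisen [3,3] rearrangement of a secondary allylic (benzyloxy)acetate forms the C3–C4 bond and sets both centres by chirality transfer.
- The allylic ester comes from (R)-benzyl glycidyl ether, the only bought stereocentre, by ylide homologation, cross-metathesis and acylation.

Assumption: the five building blocks marked "starting material" in the compound list are catalogue chemicals; target ring atoms are counted O1, C2 (carbonyl), C3, C4, C5.

**Route**

Step 1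
Reactants: 1 (R)-benzyl glycidyl ether
Product: 2 (2R)-1-(benzyloxy)but-3-en-2-ol
Conditions: Me3S+ I− (3 eq), n-BuLi (2.9 eq), THF, −10 °C to rt
Reagents that add atoms: trimethylsulfonium iodide, C[S+](C)C.[I-]
Why: Dimethylsulfonium methylide opens the epoxide at its terminal carbon and a second ylide equivalent eliminates dimethyl sulfide from the oxido sulfonium salt (Corey–Chaykovsky-type one-carbon homologation of an epoxide to an allylic alcohol), so the bought C–O stereocentre is untouched and becomes the (R)-carbinol.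

Step 2
Reactants: 2 (2R)-1-(benzyloxy)but-3-en-2-ol; 3 (Z)-1,4-bis(benzyloxy)but-2-ene (2 eq)
Product: 4 (2R,3E)-1,5-bis(benzyloxy)pent-3-en-2-ol
Conditions: second-generation Grubbs catalyst RuCl2(=CHPh)(PCy3)(H2IMes) (5 mol %), CH2Cl2, 40 °C
Reagents that add atoms: none
Why: Olefin cross-metathesis between the slowly homodimerising secondary allylic alcohol and an excess of the symmetric bis-ether is thermodynamically controlled and gives the E-alkene (typically above 10:1) without touching the carbinol centre.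

Step 3
Reactants: 4 (2R,3E)-1,5-bis(benzyloxy)pent-3-en-2-ol; 5 (benzyloxy)acetyl chloride
Product: 6 (2R,3E)-1,5-bis(benzyloxy)pent-3-en-2-yl 2-(benzyloxy)acetate
Conditions: pyridine (2 eq), DMAP (5 mol %), CH2Cl2, 0 °C to rt
Reagents that add atoms: none
Why: DMAP-catalysed O-acylation (nucleophilic acyl substitution) takes place at oxygen, so the carbinol configuration is retained.

Step 4
Reactants: 6 (2R,3E)-1,5-bis(benzyloxy)pent-3-en-2-yl 2-(benzyloxy)acetate
Product: 9 (2S,3S,4E)-2,6-bis(benzyloxy)-3-[(benzyloxy)methyl]hex-4-enoic acid, via silyl ketene acetal 7 (not isolated), via trimethylsilyl ester 8 (not isolated)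
Conditions: LiN(SiMe3)2 (1.5 eq), THF, −78 °C; Me3SiCl (2 eq), −78 °C to rt; 1 M HCl work-up
Reagents that add atoms: none
Why: Ireland–Claisen [3,3]-sigmatropic rearrangement: the lithium-chelated Z-enolate of the α-benzyloxy ester is trapped as the Z-silyl ketene acetal, which rearranges through a chair with the carbinol CH2OBn group equatorial, so the C–O chirality is transferred suprafacially to the new C2–C3 bond and gives the syn (2S,3S) acid with an E-alkene.

Step 5
Reactants: 9 (2S,3S,4E)-2,6-bis(benzyloxy)-3-[(benzyloxy)methyl]hex-4-enoic acid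
Product: 11 (2S,3S,4E)-2,6-bis(benzyloxy)-3-[(benzyloxy)methyl]-N-methoxy-N-methylhex-4-enamide, via acyl imidazolide 10 (not isolated)
Conditions: 1,1'-carbonyldiimidazole (1.2 eq), CH2Cl2, rt; then MeNH(OMe)·HCl (1.5 eq), rt
Reagents that add atoms: N,O-dimethylhydroxylamine hydrochloride, CNOC.Cl
Why: Activation as the acyl imidazolide and aminolysis (amide coupling) needs no base strong enough to epimerise the α-alkoxy centre.

Step 6
Reactants: 11 (2S,3S,4E)-2,6-bis(benzyloxy)-3-[(benzyloxy)methyl]-N-methoxy-N-methylhex-4-enamide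
Product: 14 (2S,3S)-3-(benzyloxy)-2-[(benzyloxy)methyl]-4-[methoxy(methyl)amino]-4-oxobutanoic acid, via ozonide 12 (not isolated), via aldehyde 13 (not isolated)
Conditions: O3, CH2Cl2, −78 °C; PPh3, to rt; then NaClO2, NaH2PO4, 2-methyl-2-butene, t-BuOH/H2O, rt
Reagents that add atoms: ozone, [O-][O+]=O; sodium chlorite, [Na+].[O-]Cl=O
Why: Ozonolysis with phosphine work-up cleaves the only alkene, and buffered Pinnick oxidation of the crude aldehyde gives the acid under mildly acidic conditions that neither epimerise nor β-eliminate the α-branched β-alkoxy aldehyde.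

Step 7
Reactants: 15 1,12-dibromododecane (4 eq); 16 (E)-pent-1-en-1-ylboronic acid
Product: 17 (4E)-17-bromoheptadec-4-ene
Conditions: Pd(OAc)2 (5 mol %), P(t-Bu)2Me (10 mol %), KOt-Bu (3 eq), tert-amyl alcohol, rt
Reagents that add atoms: none
Why: Palladium-catalysed alkyl–alkenyl Suzuki–Miyaura coupling with a bulky electron-rich trialkylphosphine couples the primary bromide with retention of the E-alkenylboron geometry, and the excess dibromide limits the reaction to monocoupling.

Step 8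
Reactants: 14 (2S,3S)-3-(benzyloxy)-2-[(benzyloxy)methyl]-4-[methoxy(methyl)amino]-4-oxobutanoic acid; 17 (4E)-17-bromoheptadec-4-ene
Product: 19 (2S,3S,17E)-3-(benzyloxy)-2-[(benzyloxy)methyl]-4-oxohenicos-17-enoic acid, via Grignard reagent 18 (not isolated)
Conditions: 17, Mg, THF, 45 °C; 14, t-BuMgCl (1.0 eq), THF, −40 °C; then 18 (1.5 eq), −40 to 0 °C; 1 M HCl
Reagents that add atoms: none
Why: After deprotonation of the acid by non-nucleophilic t-BuMgCl, the Grignard reagent adds only to the Weinreb amide, whose magnesium chelate survives until work-up and prevents over-addition (Weinreb ketone synthesis); the magnesium carboxylate is inert and no stereocentre is touched.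

Step 9
Reactants: 19 (2S,3S,17E)-3-(benzyloxy)-2-[(benzyloxy)methyl]-4-oxohenicos-17-enoic acid
Product: 21 (3S,4S,5R)-4-(benzyloxy)-3-[(benzyloxy)methyl]-5-[(13E)-heptadec-13-en-1-yl]-5-methyloxolan-2-one, via hydroxy acid 20 (not isolated)
Conditions: MeMgBr (3 eq), THF, −78 to −20 °C; 1 M HCl; then TsOH·H2O (cat.), CH2Cl2, rt
Reagents that add atoms: methylmagnesium bromide, C[Mg]Br
Why: Cram-chelate-controlled Grignard addition: magnesium bridges the ketone and the α-benzyloxy oxygen, MeMgBr attacks from the face of the α-hydrogen and sets the quaternary carbinol (methyl cis to the C4 oxygen, 5R in the lactone), and the γ-hydroxy acid then closes to the γ-lactone under acid catalysis.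

Step 10
Reactants: 21 (3S,4S,5R)-4-(benzyloxy)-3-[(benzyloxy)methyl]-5-[(13E)-heptadec-13-en-1-yl]-5-methyloxolan-2-one
Product: 22 (3S,4S,5R)-5-[(13E)-heptadec-13-en-1-yl]-4-hydroxy-3-(hydroxymethyl)-5-methyloxolan-2-one
Conditions: BCl3 (5 eq), pentamethylbenzene (6 eq), CH2Cl2, −78 °C; MeOH quench
Reagents that add atoms: none
Why: Lewis-acid debenzylation with BCl3 and pentamethylbenzene as cation scavenger cleaves both benzyl ethers at low temperature without hydrogen, so the E-alkene, the lactone and all three stereocentres are retained.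

**Compound list**
1 | (R)-benzyl glycidyl ether, (2R)-2-[(benzyloxy)methyl]oxirane | c1ccccc1COC[C@H]1CO1 | starting material
2 | (2R)-1-(benzyloxy)but-3-en-2-ol | C=C[C@@H](O)COCc1ccccc1 | intermediate
3 | (Z)-1,4-bis(benzyloxy)but-2-ene | c1ccccc1COC/C=C\COCc1ccccc1 | starting material
4 | (2R,3E)-1,5-bis(benzyloxy)pent-3-en-2-ol | c1ccccc1COC/C=C/[C@@H](O)COCc1ccccc1 | intermediate
5 | (benzyloxy)acetyl chloride | ClC(=O)COCc1ccccc1 | starting material
6 | (2R,3E)-1,5-bis(benzyloxy)pent-3-en-2-yl 2-(benzyloxy)acetate | c1ccccc1COC/C=C/[C@@H](OC(=O)COCc1ccccc1)COCc1ccccc1 | intermediate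
7 | [(1Z)-2-(benzyloxy)-1-{[(2R,3E)-1,5-bis(benzyloxy)pent-3-en-2-yl]oxy}ethenyl]oxy(trimethyl)silane (Z-silyl ketene acetal of 6) | c1ccccc1COC/C=C/[C@@H](O/C(O[Si](C)(C)C)=C/OCc1ccccc1)COCc1ccccc1 | intermediate
8 | trimethylsilyl (2S,3S,4E)-2,6-bis(benzyloxy)-3-[(benzyloxy)methyl]hex-4-enoate | c1ccccc1COC/C=C/[C@@H](COCc1ccccc1)[C@H](OCc1ccccc1)C(=O)O[Si](C)(C)C | intermediate
9 | (2S,3S,4E)-2,6-bis(benzyloxy)-3-[(benzyloxy)methyl]hex-4-enoic acid | c1ccccc1COC/C=C/[C@@H](COCc1ccccc1)[C@H](OCc1ccccc1)C(=O)O | intermediate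
10 | 1-[(2S,3S,4E)-2,6-bis(benzyloxy)-3-[(benzyloxy)methyl]hex-4-enoyl]-1H-imidazole | c1ccccc1COC/C=C/[C@@H](COCc1ccccc1)[C@H](OCc1ccccc1)C(=O)n1ccnc1 | intermediate
11 | (2S,3S,4E)-2,6-bis(benzyloxy)-3-[(benzyloxy)methyl]-N-methoxy-N-methylhex-4-enamide | c1ccccc1COC/C=C/[C@@H](COCc1ccccc1)[C@H](OCc1ccccc1)C(=O)N(C)OC | intermediate
12 | (2S,3S)-2-(benzyloxy)-3-[(benzyloxy)methyl]-3-{5-[(benzyloxy)methyl]-1,2,4-trioxolan-3-yl}-N-methoxy-N-methylpropanamide (ozonide, mixture at the trioxolane carbons) | c1ccccc1COCC1OOC(O1)[C@@H](COCc1ccccc1)[C@H](OCc1ccccc1)C(=O)N(C)OC | intermediate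
13 | (2S,3S)-2-(benzyloxy)-3-[(benzyloxy)methyl]-N-methoxy-N-methyl-4-oxobutanamide | O=C[C@@H](COCc1ccccc1)[C@H](OCc1ccccc1)C(=O)N(C)OC | intermediate
14 | (2S,3S)-3-(benzyloxy)-2-[(benzyloxy)methyl]-4-[methoxy(methyl)amino]-4-oxobutanoic acid | OC(=O)[C@@H](COCc1ccccc1)[C@H](OCc1ccccc1)C(=O)N(C)OC | intermediate
15 | 1,12-dibromododecane | BrCCCCCCCCCCCCBr | starting material
16 | (E)-pent-1-en-1-ylboronic acid | CCC/C=C/B(O)O | starting material
17 | (4E)-17-bromoheptadec-4-ene | CCC/C=C/CCCCCCCCCCCCBr | intermediate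
18 | [(13E)-heptadec-13-en-1-yl]magnesium bromide | CCC/C=C/CCCCCCCCCCCC[Mg]Br | intermediate
19 | (2S,3S,17E)-3-(benzyloxy)-2-[(benzyloxy)methyl]-4-oxohenicos-17-enoic acid | OC(=O)[C@@H](COCc1ccccc1)[C@H](OCc1ccccc1)C(=O)CCCCCCCCCCCC/C=C/CCC | intermediate
20 | (2S,3S,4R,17E)-3-(benzyloxy)-2-[(benzyloxy)methyl]-4-hydroxy-4-methylhenicos-17-enoic acid | CCC/C=C/CCCCCCCCCCCC[C@@](C)(O)[C@@H](OCc1ccccc1)[C@H](COCc1ccccc1)C(=O)O | intermediate
21 | (3S,4S,5R)-4-(benzyloxy)-3-[(benzyloxy)methyl]-5-[(13E)-heptadec-13-en-1-yl]-5-methyloxolan-2-one | CCC/C=C/CCCCCCCCCCCC[C@@]1(C)OC(=O)[C@@H](COCc2ccccc2)[C@@H]1OCc1ccccc1 | intermediate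
22 | (3S,4S,5R)-5-[(13E)-heptadec-13-en-1-yl]-4-hydroxy-3-(hydroxymethyl)-5-methyloxolan-2-one | CCC/C=C/CCCCCCCCCCCC[C@@]1(C)OC(=O)[C@@H](CO)[C@@H]1O | target

**Step count and risks**

Total step count: 10. Longest linear sequence: 9 (steps 1–6 and 8–10, from compound 1).

The three steps most likely to fail:

Step 2 (cross-metathesis: the E/Z ratio and homodimers decide the diastereomeric purity of the Claisen product). The fallback builds the E-alkene by olefination instead of metathesis, sets out from 2 and comes back at 4. Silylation of 2 (t-BuMe2SiCl, imidazole) gives tert-butyl{[(2R)-1-(benzyloxy)but-3-en-2-yl]oxy}dimethylsilane F1. Ozonolysis (O3, then PPh3) gives (2S)-3-(benzyloxy)-2-[(tert-butyldimethylsilyl)oxy]propanal F2. Horner–Wadsworth–Emmons olefination (triethyl phosphonoacetate, NaH) gives ethyl (2E,4R)-5-(benzyloxy)-4-[(tert-butyldimethylsilyl)oxy]pent-2-enoate F3. Reduction with i-Bu2AlH gives (2E,4R)-5-(benzyloxy)-4-[(tert-butyldimethylsilyl)oxy]pent-2-en-1-ol F4. NaH and BnBr give {[(2R,3E)-1,5-bis(benzyloxy)pent-3-en-2-yl]oxy}(tert-butyl)dimethylsilane F5, and Bu4NF returns 4.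

Step 7 (sp3–sp2 Suzuki coupling of an unactivated alkyl bromide, statistical monocoupling of a dibromide). The fallback inverts the roles of the partners, sets out from 15 and comes back at 17. Mono-dehydrobromination of 15 (KOt-Bu, THF) gives 12-bromododec-1-ene F6. Hydroboration with 9-BBN-H gives 9-(12-bromododecyl)-9-borabicyclo[3.3.1]nonane F7. This is coupled in the same pot (PdCl2(dppf), K3PO4, THF/DMF/H2O) with (1E)-1-iodopent-1-ene F8, made from pent-1-yne with Cp2Zr(H)Cl then I2, to give 17; the primary bromide is inert under these conditions.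

Step 9 (facial selectivity of the methyl addition at the quaternary centre, enolisation of the α-alkoxy ketone). The fallback sets the C5 centre by cyclisation instead of carbonyl addition, sets out from 19 and comes back at 21. Wittig methylenation of 19 (Ph3PCH3Br, KOt-Bu) gives (2S,3S,17E)-3-(benzyloxy)-2-[(benzyloxy)methyl]-4-methylidenehenicos-17-enoic acid F9. Kinetic 5-exo iodolactonisation (I2, NaHCO3, MeCN, 0 °C) gives (3S,4S,5R)-4-(benzyloxy)-3-[(benzyloxy)methyl]-5-[(13E)-heptadec-13-en-1-yl]-5-(iodomethyl)oxolan-2-one F10. The iodomethyl group is expected cis to the C4 benzyloxy group (allylic alkoxy group in the alkene plane); this should be confirmed by NOE. Radical reduction (Bu3SnH, AIBN, toluene, 80 °C) turns CH2I into the methyl group and returns 21.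

Further compounds
F1 | step 2 | tert-butyl{[(2R)-1-(benzyloxy)but-3-en-2-yl]oxy}dimethylsilane | C=C[C@@H](O[Si](C)(C)C(C)(C)C)COCc1ccccc1
F2 | step 2 | (2S)-3-(benzyloxy)-2-[(tert-butyldimethylsilyl)oxy]propanal | O=C[C@@H](O[Si](C)(C)C(C)(C)C)COCc1ccccc1
F3 | step 2 | ethyl (2E,4R)-5-(benzyloxy)-4-[(tert-butyldimethylsilyl)oxy]pent-2-enoate | CCOC(=O)/C=C/[C@@H](O[Si](C)(C)C(C)(C)C)COCc1ccccc1
F4 | step 2 | (2E,4R)-5-(benzyloxy)-4-[(tert-butyldimethylsilyl)oxy]pent-2-en-1-ol | OC/C=C/[C@@H](O[Si](C)(C)C(C)(C)C)COCc1ccccc1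
F5 | step 2 | {[(2R,3E)-1,5-bis(benzyloxy)pent-3-en-2-yl]oxy}(tert-butyl)dimethylsilane | c1ccccc1COC/C=C/[C@@H](O[Si](C)(C)C(C)(C)C)COCc1ccccc1
F6 | step 7 | 12-bromododec-1-ene | C=CCCCCCCCCCCBr
F7 | step 7 | 9-(12-bromododecyl)-9-borabicyclo[3.3.1]nonane | BrCCCCCCCCCCCCB1C2CCCC1CCC2
F8 | step 7 | (1E)-1-iodopent-1-ene | CCC/C=C/I
F9 | step 9 | (2S,3S,17E)-3-(benzyloxy)-2-[(benzyloxy)methyl]-4-methylidenehenicos-17-enoic acid | OC(=O)[C@@H](COCc1ccccc1)[C@H](OCc1ccccc1)C(=C)CCCCCCCCCCCC/C=C/CCC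
F10 | step 9 | (3S,4S,5R)-4-(benzyloxy)-3-[(benzyloxy)methyl]-5-[(13E)-heptadec-13-en-1-yl]-5-(iodomethyl)oxolan-2-one | CCC/C=C/CCCCCCCCCCCC[C@@]1(CI)OC(=O)[C@@H](COCc2ccccc2)[C@@H]1OCc1ccccc1
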